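- Free nucleophile plus free base cannot stay above acid set free once enough electrophile has gone through the nucleophile step, and that crossing is what to watch. Each passage uses one nucleophile and sets one acid free, so free nucleophile + free base − acid set free, which starts at the charged free base, drops by two per passage (protonation and salt formation leave it unchanged). Let s be the passed share of the electrophile charged: target plus half the side product, since one side product holds one passage in its two electrophiles. That quantity reaches zero at s = a, the base allowance, which for larch is 50.0%: charged free base over twice the charged electrophile.

| setting | grey | amber | larch | elm | birch |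
|---|---|---|---|---|---|
| electrophile | 13 mM | 13 mM | 13 mM | 13 mM | 13 mM |
| free base | 19 mM | 69 mM | 13.0 mM | 26.0 mM | 52.0 mM |
| protonated nucleophile | 19.5 mM | 19.5 mM | 19.5 mM | 19.5 mM | 19.5 mM |
| remark | run made earlier | run made earlier |  |  |  |
| time |  |  | 40 h | 40 h | 40 h |

| run | time / h | electrophile / % | target / % |
|---|---|---|---|
| grey | 3.00 | 80.4 | 17.2 |
| grey | 6.00 | 62.9 | 28.5 |
| grey | 8.00 | 53.3 | 33.4 |
| grey | 12.0 | 38.5 | 40.5 |
| grey | 15.0 | 30.2 | 43.2 |
| grey | 20.0 | 21.2 | 45.6 |
| amber | 1.00 | 90.9 | 8.2 |
| amber | 3.00 | 69.7 | 26.7 |
| amber | 6.00 | 44.3 | 44.2 |
| amber | 8.00 | 32.1 | 52.5 |
| amber | 12.0 | 16.3 | 61.1 |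
| amber | 15.0 | 10.0 | 65.0 |
| amber | 20.0 | 4.1 | 67.3 |

(readings scatter by 0.3 percentage points)

- a species is counted by the electrophile in it: one side product counts as two
- what was read earlier has a scatter of 0.3 percentage points, one standard deviation
- reactions considered so far: electrophile + target -> side product; acid set free + free base <-> salt of the base; electrophile + nucleophile -> acid set free + target; nucleophile + acid set free <-> protonated nucleophile

- part of the electrophile that has reacted at the end, larch
- part of the electrophile that has reacted at the end, elm
- part of the electrophile that has reacted at the end, birch
- what raising the concentration of free base from its lowest to its highest value here does to the part of the electrophile that has reacted (changes below 5 percentage points count as none) (it falls / no change / it rises)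

- Free base is the first setting. By hand, elm has a = 100% and birch 200%, while larch, with 50.0%, is the flask I expect to cross, making free base its limiting reagent. The earlier runs show the direction without a crossing: grey has a = 73.1% and s = 62.2% at 20.0 h, with 21.2% of its electrophile left, while amber has a = 265% and 4.1% left at 20.0 h.
- Time is the second setting. The step electrophile + target takes no base, so I expect larch's electrophile to keep falling past its crossing. Grey's balance already lacks 33.2% at 20.0 h, against 45.6% of target. I therefore commit to larch lying well above 50.0% in conversion, with target and side product the readings to watch.
- The forecast gives larch 88%, elm 97% and birch 99.7%, and says of the reacted part it rises, on the ground that “Larch has too little base, so the nucleophile is starved, but the side reaction still consumes electrophile”.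
- Larch gives 88.0%, elm 98.2% and birch 99.8%, so of the reacted part it rises, by 12 percentage points. In larch, 0.82% of the charged free base remains at 40.0 h, with 50.6% side product against 37.4% target. At 20.0 h larch has s = 54.1%, past its 50.0%, and acid set free, at 3.03 mM, stands above free nucleophile plus free base, at 1.97 mM.

    electrophile + target → side product (k = 0.00130 M⁻¹ s⁻¹)
    acid set free + free base ⇌ salt of the base (K = 28000 M⁻¹, k = 0.0260 M⁻¹ s⁻¹)
    electrophile + nucleophile → acid set free + target (k = 0.00480 M⁻¹ s⁻¹)
    nucleophile + acid set free ⇌ protonated nucleophile, settled at all times (K = 2200 M⁻¹)

- Take elm with 10 mM of free base instead: a = 38.5%, lower than larch's, so I look for an earlier crossing and less target. At 40.0 h it gives 83.5% conversion, 32.0% target and 51.5% side product, with s = 57.8% and 0.61% of its free base left.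

The data stem from a simulated flask for substances that don't exist; scatter was added.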